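**Plan** (drimane numbering: ring A = C1–C5 and C10, ring B = C5–C10, C11 = the exocyclic chloro carbon)
- Cuts, in retrosynthetic order: the quinone is taken back to a 2,3,5-trimethoxyphenyl group; the C11–aryl bond is cut (Negishi coupling of an α-chloroalkenylzinc); C9=C11 is traced to a C11 aldehyde made from a C9 enol triflate; ring A is cut at C1–C10 and C3–C4, leaving (R)-carvone and a three-carbon 2-sulfonylallyl unit.
- Enabling feature: in ring A the quaternary carbons C4 (gem-dimethyl) and C10 (angular methyl) flank C5–H and are spanned by C1–C2–C3. In carvone, C10 is the α′-carbon of the C9 ketone (an enolate) and C4 is the internal carbon of the isopropenyl group (a tertiary radical after hydrogen-atom transfer). An allyl unit that is electrophilic at C1 and radical-accepting at C3 therefore closes ring A in one flask.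
- Forward order: ring B is carvone; ring A is annulated in step 2; C11 is then added at C9, the chloroalkene is built, and the arene is attached and oxidised last.
- Stereochemistry: C5 comes from (R)-carvone; C10 is set by alkylation anti to the isopropenyl group, which fixes the trans ring fusion; C8 is set by α-face hydrogenation; the E alkene follows from the aldehyde enolate geometry (O, then Cl, syn to C8–H) and stereoretentive replacement of the remaining vinylic H by aryl.

Key step: step 2

Remark: the 6-epimers of 3, the C7 sulfone epimers of 7 and any C1 epimer of 11 are carried as mixtures, because each of these centres is erased later.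

Step 1
Reactants: 1 (R)-(−)-carvone
Product: 3 (5R,6S)-2,6-dimethyl-5-(prop-1-en-2-yl)cyclohex-2-en-1-one (trans-6-methylcarvone; minor 6R epimer carried along), via lithium dienolate 2 (not isolated)
Conditions: LiN(iPr)2, THF, −78 °C; MeI, −78 → 0 °C
Reagents that add atoms: iodomethane (CI)
Why: Kinetic enolate alkylation: the amide base removes one of the only α′-hydrogens (the future C10) to give the cross-conjugated dienolate, which is C-methylated; the new centre is unimportant because it is re-enolised in step 2.

Step 2
Reactants: 3 (5R,6S)-2,6-dimethyl-5-(prop-1-en-2-yl)cyclohex-2-en-1-one; 4 2,3-bis(phenylsulfonyl)prop-1-ene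
Product: 7 (4aS,8aS)-2,5,5,8a-tetramethyl-7-(phenylsulfonyl)-4a,5,6,7,8,8a-hexahydronaphthalen-1(4H)-one (both C7 epimers), via lithium dienolate 5 (not isolated), via allyl vinyl sulfone 6 (not isolated)
Conditions: LiN(iPr)2, THF, −78 °C; 4, −78 → −20 °C; then EtOH, Fe(acac)3 (30 mol %), PhSiH3, 60 °C (same flask, high dilution)
Reagents that add atoms: none
Why: In the first stage the kinetic dienolate 5 adds to the vinyl sulfone of 4 and expels benzenesulfinate (conjugate addition–elimination, SN2′), which forms C1–C10; in the second stage the iron hydride made from Fe(acac)3 and PhSiH3 transfers a hydrogen atom to the CH2 of the isopropenyl group, and the tertiary C4 radical adds to the terminal carbon C3 of the new vinyl sulfone (Giese addition), the α-sulfonyl radical then being reduced and protonated by ethanol. The closest known reaction types are the α′-alkylation of carvone enolates with 2-substituted allyl electrophiles and the iron-hydride reductive coupling of 1,1-disubstituted alkenes with vinyl sulfones. Ring A closes in the radical stage in the 6-endo-trig mode, because the sulfone polarises the acceptor so that attack at its unsubstituted terminus is favoured electronically and sterically over 5-exo attack at C2. C10 is set in the intermolecular alkylation: the isopropenyl group on C5 lies pseudo-axial in the dienolate and the electrophile enters anti to it, so C1 ends trans to C4 and closure at the non-stereogenic C4 can only give the trans-fused decalin; C5 is the carvone centre and the sulfone-bearing carbon is a throw-away centre. The step needs α′- over γ-enolisation (kinetic base, a single α′-hydrogen), C- over O-alkylation (soft Michael-type electrophile) and hydrogen-atom transfer to the electron-rich isopropenyl group in preference to the enone and the vinyl sulfone (polarity matching with the hydridic iron hydride).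

Step 3
Reactants: 7 (4aS,8aS)-2,5,5,8a-tetramethyl-7-(phenylsulfonyl)-4a,5,6,7,8,8a-hexahydronaphthalen-1(4H)-one
Product: 9 (4aS,8aS)-2,5,5,8a-tetramethyl-3,4,4a,5,6,7,8,8a-octahydronaphthalen-1-yl trifluoromethanesulfonate, via lithium enolate 8 (not isolated)
Conditions: Li, NH3/THF, t-BuOH (2 equiv), −78 °C; NH3 off; PhNTf2 (excess), THF, 0 → 25 °C
Reagents that add atoms: N-phenylbis(trifluoromethanesulfonimide) (O=S(=O)(N(c1ccccc1)S(=O)(=O)C(F)(F)F)C(F)(F)F)
Why: Dissolving-metal (Birch-type) reduction turns the enone into the C9–C8 lithium enolate, which is the only enolate possible because C10 is quaternary, and cleaves the secondary C–SO2Ph bond in the same pot; the enolate is then O-sulfonylated and no stereocentre is formed (C8 becomes sp2).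

Step 4
Reactants: 9 (4aS,8aS)-2,5,5,8a-tetramethyl-3,4,4a,5,6,7,8,8a-octahydronaphthalen-1-yl trifluoromethanesulfonate
Product: 10 (4aS,8aS)-2,5,5,8a-tetramethyl-3,4,4a,5,6,7,8,8a-octahydronaphthalene-1-carbaldehyde
Conditions: Pd(OAc)2 (5 mol %), dppp, CO (1 atm), Et3SiH, Et3N, DMF, 70 °C
Reagents that add atoms: carbon monoxide ([C-]#[O+])
Why: Palladium-catalysed reductive carbonylation (formylation) of an alkenyl triflate by oxidative addition, CO insertion and hydride transfer from the silane installs C11; no stereocentre changes.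

Step 5
Reactants: 10 (4aS,8aS)-2,5,5,8a-tetramethyl-3,4,4a,5,6,7,8,8a-octahydronaphthalene-1-carbaldehyde
Product: 11 (1S,2S,4aS,8aS)-2,5,5,8a-tetramethyldecahydronaphthalene-1-carbaldehyde
Conditions: H2 (50 bar), Pd/C (10 % palladium on carbon), EtOAc, 25 °C
Reagents that add atoms: none
Why: Heterogeneous catalytic hydrogenation (syn addition): the β face of C8=C9 is shielded by the axial C10 methyl group, so both hydrogens should arrive from the α face, which sets the 8β-methyl centre; the C9 centre formed with it is erased in step 6.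

Step 6
Reactants: 11 (1S,2S,4aS,8aS)-2,5,5,8a-tetramethyldecahydronaphthalene-1-carbaldehyde
Product: 13 (E)-[(2S,4aS,8aS)-2,5,5,8a-tetramethyloctahydronaphthalen-1(2H)-ylidene]methyl trifluoromethanesulfonate, via potassium enolate 12 (not isolated)
Conditions: KH, THF, 0 °C; PhNTf2, 0 → 25 °C
Reagents that add atoms: N-phenylbis(trifluoromethanesulfonimide) (O=S(=O)(N(c1ccccc1)S(=O)(=O)C(F)(F)F)C(F)(F)F)
Why: Aldehyde enolate O-triflation: the enolate oxygen should sit on the C8 side, where only the equatorial hydrogen lies in the alkene plane (the 8β-methyl is axial), and not next to the C1 methylene on the C10 side (allylic 1,3-strain), which sets the E geometry.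

Step 7
Reactants: 13 (E)-[(2S,4aS,8aS)-2,5,5,8a-tetramethyloctahydronaphthalen-1(2H)-ylidene]methyl trifluoromethanesulfonate
Product: 14 (1E,2S,4aS,8aS)-1-(chloromethylidene)-2,5,5,8a-tetramethyldecahydronaphthalene
Conditions: Ni(cod)2 (10 mol %), LiCl, DMA/THF, 25 °C
Reagents that add atoms: lithium chloride ([Li+].[Cl-])
Why: Nickel-catalysed halogen exchange of an enol triflate (oxidative addition to zerovalent nickel, triflate/chloride exchange, reductive elimination) proceeds with retention at the alkene carbon, so chlorine inherits the position syn to C8.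

Step 8
Reactants: 15 3-bromo-4,5-dimethoxybenzaldehyde
Product: 17 3-bromo-4,5-dimethoxyphenol, via aryl formate 16 (not isolated)
Conditions: mCPBA, CH2Cl2, 25 °C; then K2CO3 (cat.), MeOH
Reagents that add atoms: 3-chloroperoxybenzoic acid (OOC(=O)c1cccc(Cl)c1)
Why: Baeyer–Villiger (Dakin-type) oxidation: the electron-rich aryl group migrates to oxygen and the formate is removed by methanolysis; no stereocentre.

Step 9
Reactants: 17 3-bromo-4,5-dimethoxyphenol
Product: 18 1-bromo-2,3,5-trimethoxybenzene
Conditions: MeI, K2CO3, acetone, reflux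
Reagents that add atoms: iodomethane (CI)
Why: Williamson ether synthesis on the phenoxide; no stereocentre.

Step 10
Reactants: 14 (1E,2S,4aS,8aS)-1-(chloromethylidene)-2,5,5,8a-tetramethyldecahydronaphthalene; 18 1-bromo-2,3,5-trimethoxybenzene
Product: 21 (1E,2S,4aS,8aS)-1-[chloro(2,3,5-trimethoxyphenyl)methylidene]-2,5,5,8a-tetramethyldecahydronaphthalene, via chloroalkenyllithium 19 (not isolated), via chloroalkenylzinc chloride 20 (not isolated)
Conditions: s-BuLi, THF/Et2O/pentane, −105 °C; ZnCl2, −105 → −40 °C; 18, Pd2(dba)3 (2.5 mol %), SPhos, THF, 25 → 45 °C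
Reagents that add atoms: none
Why: Deprotonation geminal to chlorine, transmetalation to zinc and Negishi coupling all go with retention, so the aryl group takes the place of the vinylic hydrogen syn to C10 and chlorine stays syn to C8 (E alkene); the aryl bromide should undergo oxidative addition in preference to the hindered alkenyl chloride.

Step 11
Reactants: 21 (1E,2S,4aS,8aS)-1-[chloro(2,3,5-trimethoxyphenyl)methylidene]-2,5,5,8a-tetramethyldecahydronaphthalene
Product: 22 2-{(E)-chloro[(2S,4aS,8aS)-2,5,5,8a-tetramethyloctahydronaphthalen-1(2H)-ylidene]methyl}-6-methoxycyclohexa-2,5-diene-1,4-dione (target)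
Conditions: (NH4)2Ce(NO3)6, MeCN/H2O, 0 °C
Reagents that add atoms: water (O)
Why: Oxidative demethylation: the para-related 2′- and 5′-methoxy groups are oxidised to the 1,4-quinone with water as the oxygen source while the 3′-methoxy group stays, giving the 2-alkenyl-6-methoxybenzoquinone; no stereocentre is touched.

**Compound list**
1 | (R)-(−)-carvone, (5R)-2-methyl-5-(prop-1-en-2-yl)cyclohex-2-en-1-one | CC1=CC[C@H](CC1=O)C(C)=C | starting material
2 | lithium (3R)-6-methyl-3-(prop-1-en-2-yl)cyclohexa-1,5-dien-1-olate (α′-dienolate of 1) | CC1=CC[C@@H](C(C)=C)C=C1O[Li] | intermediate (not isolated)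
3 | (5R,6S)-2,6-dimethyl-5-(prop-1-en-2-yl)cyclohex-2-en-1-one | CC1=CC[C@@H](C(C)=C)[C@H](C)C1=O | intermediate
4 | 2,3-bis(phenylsulfonyl)prop-1-ene | C=C(CS(=O)(=O)c1ccccc1)S(=O)(=O)c1ccccc1 | starting material
5 | lithium (3S)-2,6-dimethyl-3-(prop-1-en-2-yl)cyclohexa-1,5-dien-1-olate (α′-dienolate of 3) | CC1=CC[C@@H](C(C)=C)C(C)=C1O[Li] | intermediate (not isolated)
6 | (5S,6S)-2,6-dimethyl-6-[2-(phenylsulfonyl)prop-2-en-1-yl]-5-(prop-1-en-2-yl)cyclohex-2-en-1-one (allyl group trans to isopropenyl) | CC1=CC[C@@H](C(C)=C)[C@](C)(CC(=C)S(=O)(=O)c2ccccc2)C1=O | intermediate (not isolated)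
7 | (4aS,8aS)-2,5,5,8a-tetramethyl-7-(phenylsulfonyl)-4a,5,6,7,8,8a-hexahydronaphthalen-1(4H)-one (trans-fused; C7 epimers) | O=C2C(C)=CC[C@H]3C(C)(C)CC(S(=O)(=O)c4ccccc4)C[C@]23C | intermediate
8 | lithium (4aS,8aS)-2,5,5,8a-tetramethyl-3,4,4a,5,6,7,8,8a-octahydronaphthalen-1-olate | [Li]OC2=C(C)CC[C@H]3C(C)(C)CCC[C@]23C | intermediate (not isolated)
9 | (4aS,8aS)-2,5,5,8a-tetramethyl-3,4,4a,5,6,7,8,8a-octahydronaphthalen-1-yl trifluoromethanesulfonate | FC(F)(F)S(=O)(=O)OC2=C(C)CC[C@H]3C(C)(C)CCC[C@]23C | intermediate
10 | (4aS,8aS)-2,5,5,8a-tetramethyl-3,4,4a,5,6,7,8,8a-octahydronaphthalene-1-carbaldehyde | O=CC2=C(C)CC[C@H]3C(C)(C)CCC[C@]23C | intermediate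
11 | (1S,2S,4aS,8aS)-2,5,5,8a-tetramethyldecahydronaphthalene-1-carbaldehyde | O=C[C@H]2[C@@H](C)CC[C@H]3C(C)(C)CCC[C@]23C | intermediate
12 | potassium (E)-[(2S,4aS,8aS)-2,5,5,8a-tetramethyloctahydronaphthalen-1(2H)-ylidene]methanolate | [K]O/C=C2\[C@@H](C)CC[C@H]3C(C)(C)CCC[C@]23C | intermediate (not isolated)
13 | (E)-[(2S,4aS,8aS)-2,5,5,8a-tetramethyloctahydronaphthalen-1(2H)-ylidene]methyl trifluoromethanesulfonate | FC(F)(F)S(=O)(=O)O/C=C2\[C@@H](C)CC[C@H]3C(C)(C)CCC[C@]23C | intermediate
14 | (1E,2S,4aS,8aS)-1-(chloromethylidene)-2,5,5,8a-tetramethyldecahydronaphthalene | Cl/C=C2\[C@@H](C)CC[C@H]3C(C)(C)CCC[C@]23C | intermediate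
15 | 3-bromo-4,5-dimethoxybenzaldehyde | COc1cc(C=O)cc(Br)c1OC | starting material
16 | 3-bromo-4,5-dimethoxyphenyl formate | COc1cc(OC=O)cc(Br)c1OC | intermediate (not isolated)
17 | 3-bromo-4,5-dimethoxyphenol | COc1cc(O)cc(Br)c1OC | intermediate
18 | 1-bromo-2,3,5-trimethoxybenzene | COc1cc(OC)cc(Br)c1OC | intermediate
19 | chloroalkenyllithium from 14 (Li in place of the vinylic H, syn to C8a) | [Li]/C(Cl)=C2/[C@@H](C)CC[C@H]3C(C)(C)CCC[C@]23C | intermediate (not isolated)
20 | chloroalkenylzinc chloride from 19 (same geometry) | Cl[Zn]/C(Cl)=C2/[C@@H](C)CC[C@H]3C(C)(C)CCC[C@]23C | intermediate (not isolated)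
21 | (1E,2S,4aS,8aS)-1-[chloro(2,3,5-trimethoxyphenyl)methylidene]-2,5,5,8a-tetramethyldecahydronaphthalene | COc1cc(OC)cc(/C(Cl)=C2/[C@@H](C)CC[C@H]3C(C)(C)CCC[C@]23C)c1OC | intermediate
22 | 2-{(E)-chloro[(2S,4aS,8aS)-2,5,5,8a-tetramethyloctahydronaphthalen-1(2H)-ylidene]methyl}-6-methoxycyclohexa-2,5-diene-1,4-dione | COC1=CC(=O)C=C(/C(Cl)=C2/[C@@H](C)CC[C@H]3C(C)(C)CCC[C@]23C)C1=O | target

**Step count and risks**
Total: 11 steps. Longest linear sequence: 9 steps (steps 1–7, 10 and 11, from 1).

The three steps most likely to fail are steps 2, 5 and 10.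

Step 2. In the first stage, proton transfer from the acidic allylic CH2 of 4 to the hindered dienolate, or a second addition to the new vinyl sulfone, may compete with the SN2′ alkylation. In the second stage, the benzenesulfinate left in the flask may add back reversibly to the vinyl sulfone, and simple reduction of the isopropenyl group or of the vinyl sulfone may outrun ring closure. The fallback sets out from 3 and comes back at 9. The lithium dienolate of 3 is alkylated with (Z)-3-bromo-1-iodoprop-1-ene, again anti to the isopropenyl group, to give the vinyl iodide F1. An intramolecular reductive Heck reaction (Pd(OAc)2, PPh3, HCO2Na, DMF, 80 °C) closes ring A by 6-exo-trig carbopalladation of the isopropenyl group; formate then reduces the neopentyl palladium species, which has no β-hydrogen, and this gives the dienone F2. Hydrogenation of both C=C bonds (H2, Pd/C) gives the saturated ketone F3, and KN(SiMe3)2 with PhNTf2 converts it into 9.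

Step 5. Hydrogen delivery to the tetrasubstituted C8=C9 bond, flanked by a quaternary carbon, may be slow or facially unselective, and the aldehyde may be over-reduced or lost by decarbonylation. The fallback sets out from 9 and comes back at 11. Kumada coupling of 9 with Me3SiCH2MgCl (Pd(PPh3)4, THF) gives the allylsilane F4. Protodesilylation with CF3CO2H moves the double bond to C9=C11 and delivers the proton to C8 from the unhindered α face, giving the exocyclic alkene F5 with the 8β-methyl group. Hydroboration with 9-BBN from the α face and oxidation (H2O2, NaOH) give the primary alcohol F6, and Dess–Martin oxidation gives 11.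

Step 10. The chloroalkenyllithium may lose LiCl (α-elimination followed by carbene C–H insertion) or lose its configuration before transmetalation, and reductive elimination at the crowded tetrasubstituted alkene carbon may stall. The fallback sets out from 14 and comes back at 21, with the polarity of the coupling partners inverted so that no carbenoid has to survive above −100 °C. Carbenoid 19 is quenched at −105 °C with iodine, with retention, to give the 1-chloro-1-iodoalkene F7. Bromide 18 is converted by bromine–lithium exchange (n-BuLi, THF, −78 °C) and B(OMe)3, then aqueous acid, into the boronic acid F8. A Suzuki–Miyaura coupling that is selective for the C–I bond (Pd(OAc)2, SPhos, K3PO4, toluene/H2O) then gives 21.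

**Further compounds**
F1 | step 2 | (5S,6S)-6-[(2Z)-3-iodoprop-2-en-1-yl]-2,6-dimethyl-5-(prop-1-en-2-yl)cyclohex-2-en-1-one | CC1=CC[C@@H](C(C)=C)[C@](C)(C/C=C\I)C1=O
F2 | step 2 | (4aS,8aS)-2,5,5,8a-tetramethyl-4a,5,8,8a-tetrahydronaphthalen-1(4H)-one | O=C2C(C)=CC[C@H]3C(C)(C)C=CC[C@]23C
F3 | step 2 | (4aS,8aS)-2,5,5,8a-tetramethyloctahydronaphthalen-1(2H)-one (C2 epimers) | O=C2C(C)CC[C@H]3C(C)(C)CCC[C@]23C
F4 | step 5 | trimethyl{[(4aS,8aS)-2,5,5,8a-tetramethyl-3,4,4a,5,6,7,8,8a-octahydronaphthalen-1-yl]methyl}silane | C[Si](C)(C)CC2=C(C)CC[C@H]3C(C)(C)CCC[C@]23C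
F5 | step 5 | (2S,4aS,8aS)-2,5,5,8a-tetramethyl-1-methylidenedecahydronaphthalene | C=C2[C@@H](C)CC[C@H]3C(C)(C)CCC[C@]23C
F6 | step 5 | [(1S,2S,4aS,8aS)-2,5,5,8a-tetramethyldecahydronaphthalen-1-yl]methanol | OC[C@H]2[C@@H](C)CC[C@H]3C(C)(C)CCC[C@]23C
F7 | step 10 | (1Z,2S,4aS,8aS)-1-[chloro(iodo)methylidene]-2,5,5,8a-tetramethyldecahydronaphthalene | I/C(Cl)=C2/[C@@H](C)CC[C@H]3C(C)(C)CCC[C@]23C
F8 | step 10 | (2,3,5-trimethoxyphenyl)boronic acid | COc1cc(OC)cc(B(O)O)c1OC
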